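**Plan**
- The target is achiral. Working backwards, the O5 ethyl and O7 silyl masks come off last. The pyranone is cut at O1–C2 and C3–C4 (an ortho-hydroxyaryl aryloxy ynone, from an aryloxyacetylide and an aldehyde) and at C4–C4a (ortho-formylation).
- Ring A (C4a, C5, C6, C7, C8, C8a) is a phloroglucinol: its three oxygens (O1 on C8a, OH on C5, OH on C7) each need a different fate, and its prenyl group on C8 sits between O1 and O7. It is cut at C8–C8a, C6–C7 and C4a–C8a into 3-ethoxycyclobutenone and a prenyl-substituted siloxyalkyne.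
- Forward: ring A is built first by benzannulation, with O1 free, O5 as an ethyl ether and O7 as a silyl ether. C4 is then placed on C4a, the C3–C2–OAr unit is added, the pyranone closes by O1 onto C2, and O5, then O7, are unmasked.
- Stereochemistry: nothing has to be set; the carbinol centre formed in step 7 is racemic and is removed in step 8.

Key step: step 4

Remark: ethoxyacetylene is taken as the commercial solution in hexanes; the only alkene of the target carries two identical methyl groups, so it has no configuration.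

**Step 1**
Reactants: 1 ethoxyacetylene; 2 acetyl chloride
Product: 4 3-ethoxycyclobut-2-en-1-one, via ketene 3 (not isolated)
Conditions: Et3N, Et2O, 0 °C → rt (slow addition of 2)
Reagents that add atoms: none
Why: Ketene released from acetyl chloride by Et3N should undergo thermal (2+2) cycloaddition with the electron-rich ynol ether, the ketene carbonyl carbon bonding to the unsubstituted alkyne carbon, to give the vinylogous ester.

**Step 2**
Reactants: 5 4-methylpent-3-enoic acid
Product: 6 ethyl 4-methylpent-3-enoate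
Conditions: EtI, K2CO3, DMF, rt
Reagents that add atoms: iodoethane CCI
Why: Carboxylate O-alkylation (SN2) under weakly basic conditions avoids the acid-induced lactonisation that a Fischer esterification of this β,γ-unsaturated acid would invite.

**Step 3**
Reactants: 6 ethyl 4-methylpent-3-enoate
Product: 9 triisopropyl[(5-methylhex-4-en-1-yn-1-yl)oxy]silane, via lithium dibromoenolate 7 (not isolated), via lithium ynolate 8 (not isolated)
Conditions: CH2Br2, lithium 2,2,6,6-tetramethylpiperidide (LiTMP), THF, −78 °C; LiN(SiMe3)2; n-BuLi, −78 °C → rt; then i-Pr3SiCl, −78 → 0 °C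
Reagents that add atoms: dibromomethane BrCBr; chlorotriisopropylsilane CC(C)[Si](Cl)(C(C)C)C(C)C
Why: Kowalski ester homologation: LiCHBr2 adds to the ester, the derived dibromo enolate 7 undergoes bromine–lithium exchange and a carbenoid 1,2-shift of the prenyl group to ynolate 8, and the bulky silyl chloride should silylate on oxygen to give the ynol silyl ether.

**Step 4**
Reactants: 4 3-ethoxycyclobut-2-en-1-one; 9 triisopropyl[(5-methylhex-4-en-1-yn-1-yl)oxy]silane
Product: 14 5-ethoxy-2-(3-methylbut-2-en-1-yl)-3-[(triisopropylsilyl)oxy]phenol, via vinylketene 10 (not isolated), via vinylcyclobutenone 11 (not isolated), via dienylketene 12 (not isolated), via cyclohexadienone 13 (not isolated)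
Conditions: 9 (1.2 equiv), PhMe, 80 °C then 110 °C, sealed tube (4 added slowly)
Reagents that add atoms: none
Why: Heat opens 4 by four-electron conrotatory electrocyclic cleavage to 2-ethoxyvinylketene 10, which adds (2+2) to ynol ether 9 with the electron-rich prenyl-bearing alkyne carbon bonding to the ketene carbonyl carbon (C8–C8a) and the siloxy carbon to the ketene alpha carbon (C7–C6), giving cyclobutenone 11. A second four-electron opening of 11 gives dienylketene 12, and ring A closes by thermal six-electron disrotatory electrocyclisation between the ketene carbon and the terminal methylene (C8a–C4a) to dienone 13, which enolises to phenol 14. The closest known reaction is the Danheiser benzannulation of 3-alkylcyclobutenones with siloxyalkynes to resorcinol monosilyl ethers; the alkoxy group on the cyclobutenone is the one new variable and is expected to raise the temperature needed for the first ring opening. No lasting stereocentre arises, since the sp3 carbon of 11 is planarised on ring opening and the alkene geometries of 12 interconvert through 11 until the cyclisable (3E) isomer is consumed. The one selectivity required is the orientation of the (2+2) step, and the polarisation of the siloxyalkyne (oxygen-bearing carbon electrophilic, the other carbon nucleophilic) secures it, so prenyl lands between the new hydroxyl and the siloxy group and O1, O5 and O7 emerge as OH, OEt and OSi. The medium is neutral, which the prenyl alkene and the silyl ether should tolerate, and slow addition of 4 keeps the ketene concentration low so that the product phenol is not acylated.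

**Step 5**
Reactants: 14 5-ethoxy-2-(3-methylbut-2-en-1-yl)-3-[(triisopropylsilyl)oxy]phenol
Product: 15 6-ethoxy-2-hydroxy-3-(3-methylbut-2-en-1-yl)-4-[(triisopropylsilyl)oxy]benzaldehyde
Conditions: anhydrous MgCl2, Et3N, (CH2O)n, MeCN, 80 °C
Reagents that add atoms: paraformaldehyde (as formaldehyde) C=O
Why: In the magnesium-mediated ortho-formylation (Casnati–Skattebøl) the magnesium phenoxide delivers formaldehyde only to an ortho carbon, and since C8 is blocked by prenyl the formyl group should enter at C4a between the hydroxyl and the ethoxy group, the hydroxymethyl stage being oxidised in situ by a second formaldehyde.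

**Step 6**
Reactants: 16 4-methoxyphenol
Product: 17 1-{[(E)-1,2-dichloroethenyl]oxy}-4-methoxybenzene
Conditions: Cl2C=CHCl, K2CO3, DMF, 70 °C
Reagents that add atoms: trichloroethylene ClC=C(Cl)Cl
Why: Elimination of HCl from trichloroethylene gives dichloroacetylene, to which the phenoxide adds in anti fashion (elimination–addition), giving the (E)-dichlorovinyl ether as a storable precursor of the aryloxyacetylide.

**Step 7**
Reactants: 17 1-{[(E)-1,2-dichloroethenyl]oxy}-4-methoxybenzene; 15 6-ethoxy-2-hydroxy-3-(3-methylbut-2-en-1-yl)-4-[(triisopropylsilyl)oxy]benzaldehyde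
Product: 19 rac-3-ethoxy-2-[1-hydroxy-3-(4-methoxyphenoxy)prop-2-yn-1-yl]-6-(3-methylbut-2-en-1-yl)-5-[(triisopropylsilyl)oxy]phenol, via lithium aryloxyacetylide 18 (not isolated)
Conditions: 17 (2.5 equiv), n-BuLi (5.2 equiv), THF, −78 → −40 °C; then 15, −78 → −20 °C; pH 7 phosphate buffer; used crude
Reagents that add atoms: none
Why: n-BuLi converts 17 by deprotonation, loss of LiCl and chlorine–lithium exchange into acetylide 18, of which one equivalent deprotonates the phenol and a second adds to the aldehyde (acetylide 1,2-addition); the carbinol centre is formed as a racemate and is removed in step 8.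

**Step 8**
Reactants: 19 rac-3-ethoxy-2-[1-hydroxy-3-(4-methoxyphenoxy)prop-2-yn-1-yl]-6-(3-methylbut-2-en-1-yl)-5-[(triisopropylsilyl)oxy]phenol
Product: 21 5-ethoxy-2-(4-methoxyphenoxy)-8-(3-methylbut-2-en-1-yl)-7-[(triisopropylsilyl)oxy]-4H-chromen-4-one, via aryloxy ynone 20 (not isolated)
Conditions: MnO2, CH2Cl2, rt; filter; K2CO3, acetone, rt
Reagents that add atoms: none
Why: MnO2 oxidises the benzylic and propargylic alcohol under neutral conditions that spare the ynol ether, and the ortho phenoxide should then add to the alkyne carbon bearing the aryloxy group (6-endo-dig oxa-Michael cyclisation of an ortho-hydroxyaryl ynone), an orientation that both the ketone and the oxygen substituent favour over 5-exo closure.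

**Step 9**
Reactants: 21 5-ethoxy-2-(4-methoxyphenoxy)-8-(3-methylbut-2-en-1-yl)-7-[(triisopropylsilyl)oxy]-4H-chromen-4-one
Product: 22 5-hydroxy-2-(4-methoxyphenoxy)-8-(3-methylbut-2-en-1-yl)-7-[(triisopropylsilyl)oxy]-4H-chromen-4-one
Conditions: BCl3 (1 M in CH2Cl2), CH2Cl2, −78 → −20 °C; cold aq NaHCO3
Reagents that add atoms: none
Why: BCl3 binds between the C4 carbonyl and the peri O5, so chloride should cleave only that ethyl group (chelation-directed ether cleavage), leaving the unchelated anisole methyl ether, and with O7 still silylated no phenol is free to cyclise onto the prenyl alkene.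

**Step 10**
Reactants: 22 5-hydroxy-2-(4-methoxyphenoxy)-8-(3-methylbut-2-en-1-yl)-7-[(triisopropylsilyl)oxy]-4H-chromen-4-one
Product: 23 5,7-dihydroxy-2-(4-methoxyphenoxy)-8-(3-methylbut-2-en-1-yl)-4H-chromen-4-one
Conditions: n-Bu4NF, AcOH, THF, 0 °C
Reagents that add atoms: none
Why: Fluoride cleaves the aryl silyl ether readily because the phenoxide is a good leaving group on silicon, and buffering with acetic acid keeps hydroxide away from the electrophilic C2 of the aryloxypyranone.

**Compound list**
1 | ethoxyacetylene (ethoxyethyne) | CCOC#C | starting material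
2 | acetyl chloride | CC(=O)Cl | starting material
3 | ketene (ethenone) | C=C=O | intermediate
4 | 3-ethoxycyclobut-2-en-1-one | CCOC1=CC(=O)C1 | intermediate
5 | 4-methylpent-3-enoic acid | CC(C)=CCC(=O)O | starting material
6 | ethyl 4-methylpent-3-enoate | CCOC(=O)CC=C(C)C | intermediate
7 | lithium 1,1-dibromo-5-methylhexa-1,4-dien-2-olate | [Li+].[O-]C(CC=C(C)C)=C(Br)Br | intermediate
8 | lithium 5-methylhex-4-en-1-yn-1-olate | [Li+].[O-]C#CCC=C(C)C | intermediate
9 | triisopropyl[(5-methylhex-4-en-1-yn-1-yl)oxy]silane | CC(C)=CCC#CO[Si](C(C)C)(C(C)C)C(C)C | intermediate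
10 | 3-ethoxybuta-1,3-dien-1-one | CCOC(=C)C=C=O | intermediate
11 | rac-4-(1-ethoxyethenyl)-2-(3-methylbut-2-en-1-yl)-3-[(triisopropylsilyl)oxy]cyclobut-2-en-1-one | CCOC(=C)C1C(=O)C(CC=C(C)C)=C1O[Si](C(C)C)(C(C)C)C(C)C | intermediate
12 | (3E)-5-ethoxy-2-(3-methylbut-2-en-1-yl)-3-[(triisopropylsilyl)oxy]hexa-1,3,5-trien-1-one | C=C(OCC)/C=C(O[Si](C(C)C)(C(C)C)C(C)C)\C(CC=C(C)C)=C=O | intermediate
13 | 5-ethoxy-2-(3-methylbut-2-en-1-yl)-3-[(triisopropylsilyl)oxy]cyclohexa-2,4-dien-1-one | CCOC1=CC(O[Si](C(C)C)(C(C)C)C(C)C)=C(CC=C(C)C)C(=O)C1 | intermediate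
14 | 5-ethoxy-2-(3-methylbut-2-en-1-yl)-3-[(triisopropylsilyl)oxy]phenol | CCOc1cc(O)c(CC=C(C)C)c(O[Si](C(C)C)(C(C)C)C(C)C)c1 | intermediate
15 | 6-ethoxy-2-hydroxy-3-(3-methylbut-2-en-1-yl)-4-[(triisopropylsilyl)oxy]benzaldehyde | CCOc1cc(O[Si](C(C)C)(C(C)C)C(C)C)c(CC=C(C)C)c(O)c1C=O | intermediate
16 | 4-methoxyphenol | COc1ccc(O)cc1 | starting material
17 | 1-{[(E)-1,2-dichloroethenyl]oxy}-4-methoxybenzene | COc1ccc(O/C(Cl)=C\Cl)cc1 | intermediate
18 | lithium (4-methoxyphenoxy)acetylide | [Li+].[C-]#COc1ccc(OC)cc1 | intermediate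
19 | rac-3-ethoxy-2-[1-hydroxy-3-(4-methoxyphenoxy)prop-2-yn-1-yl]-6-(3-methylbut-2-en-1-yl)-5-[(triisopropylsilyl)oxy]phenol | CCOc1cc(O[Si](C(C)C)(C(C)C)C(C)C)c(CC=C(C)C)c(O)c1C(O)C#COc1ccc(OC)cc1 | intermediate
20 | 1-{6-ethoxy-2-hydroxy-3-(3-methylbut-2-en-1-yl)-4-[(triisopropylsilyl)oxy]phenyl}-3-(4-methoxyphenoxy)prop-2-yn-1-one | CCOc1cc(O[Si](C(C)C)(C(C)C)C(C)C)c(CC=C(C)C)c(O)c1C(=O)C#COc1ccc(OC)cc1 | intermediate
21 | 5-ethoxy-2-(4-methoxyphenoxy)-8-(3-methylbut-2-en-1-yl)-7-[(triisopropylsilyl)oxy]-4H-chromen-4-one | CCOc1cc(O[Si](C(C)C)(C(C)C)C(C)C)c(CC=C(C)C)c2oc(Oc3ccc(OC)cc3)cc(=O)c12 | intermediate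
22 | 5-hydroxy-2-(4-methoxyphenoxy)-8-(3-methylbut-2-en-1-yl)-7-[(triisopropylsilyl)oxy]-4H-chromen-4-one | Oc1cc(O[Si](C(C)C)(C(C)C)C(C)C)c(CC=C(C)C)c2oc(Oc3ccc(OC)cc3)cc(=O)c12 | intermediate
23 | 5,7-dihydroxy-2-(4-methoxyphenoxy)-8-(3-methylbut-2-en-1-yl)-4H-chromen-4-one | COc1ccc(Oc2cc(=O)c3c(O)cc(O)c(CC=C(C)C)c3o2)cc1 | target

**Count**
Total steps: 10. Longest linear sequence: 8 steps (5 → 6 → 9 → 14 → 15 → 19 → 21 → 22 → 23, that is steps 2, 3, 4, 5, 7, 8, 9, 10).

**Steps most likely to fail**

Step 4. The vinylogous-ester cyclobutenone may open too slowly. At the temperature then needed, the siloxyalkyne could isomerise to a silylketene by 1,3-silyl shift, and ketene 10 could be lost to self-condensation or to acylation of the product phenol. The fallback generates the same ketene at room temperature by photochemical Wolff rearrangement of a diazo ketone; it sets out from siloxyalkyne 9 and returns at phenol 14. Ethyl vinyl ether would be lithiated (t-BuLi, THF, −78 → 0 °C) and acylated with N-methoxy-N-methylacetamide to give 3-ethoxybut-3-en-2-one F1. Its lithium enolate (LiN(SiMe3)2, −78 °C) would be trifluoroacetylated with 2,2,2-trifluoroethyl trifluoroacetate to 5-ethoxy-1,1,1-trifluorohex-5-ene-2,4-dione F2. Diazo transfer from methanesulfonyl azide (Et3N, water, MeCN), with loss of the trifluoroacetyl group, would give 1-diazo-3-ethoxybut-3-en-2-one F3. Irradiation of F3 with 9 in CH2Cl2 at room temperature, followed by brief warming to finish the electrocyclic steps, should lead through 10, 11, 12 and 13 to 14.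

Step 7. The electron-rich benzylic carbinol carries an ynol ether and may ionise on work-up or handling (Meyer–Schuster-type collapse to an aryl cinnamate, then lactonisation to a coumarin). Addition to the deactivated phenoxide-aldehyde may also stall. The fallback avoids the acetylide and the ynone of step 8 by introducing the aryloxy group through addition–elimination on a 2-sulfinylchromone; it sets out from aldehyde 15 and returns at chromone 21.
- MeMgBr (excess, THF, 0 °C) would give rac-3-ethoxy-2-(1-hydroxyethyl)-6-(3-methylbut-2-en-1-yl)-5-[(triisopropylsilyl)oxy]phenol F4.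
- MnO2 would oxidise it to 1-{6-ethoxy-2-hydroxy-3-(3-methylbut-2-en-1-yl)-4-[(triisopropylsilyl)oxy]phenyl}ethan-1-one F5.
- NaH and CS2 in THF, then mild acidification, would give 5-ethoxy-4-hydroxy-8-(3-methylbut-2-en-1-yl)-7-[(triisopropylsilyl)oxy]-2H-chromene-2-thione F6.
- S-Methylation (MeI, K2CO3, acetone) would give 5-ethoxy-8-(3-methylbut-2-en-1-yl)-2-(methylsulfanyl)-7-[(triisopropylsilyl)oxy]-4H-chromen-4-one F7.
- One equivalent of mCPBA at −40 °C, where sulfur should be oxidised faster than the trisubstituted alkene, would give rac-5-ethoxy-2-(methanesulfinyl)-8-(3-methylbut-2-en-1-yl)-7-[(triisopropylsilyl)oxy]-4H-chromen-4-one F8.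
- 4-Methoxyphenol 16 with K2CO3 in DMF would displace the sulfinyl group to give 21.

Step 9. Chloride may attack the Lewis-acid-activated C2 and expel the aryloxy group, in competition with the chelation-directed cleavage of the ethyl ether. The fallback cleaves the ethyl ether before any aryloxy group is present; it sets out from aldehyde 15 and returns at 22. It follows the preceding fallback as far as 5-ethoxy-8-(3-methylbut-2-en-1-yl)-2-(methylsulfanyl)-7-[(triisopropylsilyl)oxy]-4H-chromen-4-one F7, whose C2 carries only a poor leaving group.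
- BCl3 (CH2Cl2, −78 → −20 °C) would give 5-hydroxy-8-(3-methylbut-2-en-1-yl)-2-(methylsulfanyl)-7-[(triisopropylsilyl)oxy]-4H-chromen-4-one F9.
- One equivalent of mCPBA at −40 °C would give rac-5-hydroxy-2-(methanesulfinyl)-8-(3-methylbut-2-en-1-yl)-7-[(triisopropylsilyl)oxy]-4H-chromen-4-one F10.
- 4-Methoxyphenol 16 with K2CO3 (two equivalents, DMF) would displace the sulfinyl group to give 22, which is desilylated as in step 10.

**Further compounds**
F1 | step 4 | 3-ethoxybut-3-en-2-one | CCOC(=C)C(C)=O
F2 | step 4 | 5-ethoxy-1,1,1-trifluorohex-5-ene-2,4-dione | CCOC(=C)C(=O)CC(=O)C(F)(F)F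
F3 | step 4 | 1-diazo-3-ethoxybut-3-en-2-one | CCOC(=C)C(=O)C=[N+]=[N-]
F4 | step 7 | rac-3-ethoxy-2-(1-hydroxyethyl)-6-(3-methylbut-2-en-1-yl)-5-[(triisopropylsilyl)oxy]phenol | CCOc1cc(O[Si](C(C)C)(C(C)C)C(C)C)c(CC=C(C)C)c(O)c1C(C)O
F5 | step 7 | 1-{6-ethoxy-2-hydroxy-3-(3-methylbut-2-en-1-yl)-4-[(triisopropylsilyl)oxy]phenyl}ethan-1-one | CCOc1cc(O[Si](C(C)C)(C(C)C)C(C)C)c(CC=C(C)C)c(O)c1C(C)=O
F6 | step 7 | 5-ethoxy-4-hydroxy-8-(3-methylbut-2-en-1-yl)-7-[(triisopropylsilyl)oxy]-2H-chromene-2-thione | CCOc1cc(O[Si](C(C)C)(C(C)C)C(C)C)c(CC=C(C)C)c2oc(=S)cc(O)c12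
F7 | step 7 | 5-ethoxy-8-(3-methylbut-2-en-1-yl)-2-(methylsulfanyl)-7-[(triisopropylsilyl)oxy]-4H-chromen-4-one | CCOc1cc(O[Si](C(C)C)(C(C)C)C(C)C)c(CC=C(C)C)c2oc(SC)cc(=O)c12
F8 | step 7 | rac-5-ethoxy-2-(methanesulfinyl)-8-(3-methylbut-2-en-1-yl)-7-[(triisopropylsilyl)oxy]-4H-chromen-4-one | CCOc1cc(O[Si](C(C)C)(C(C)C)C(C)C)c(CC=C(C)C)c2oc(S(C)=O)cc(=O)c12
F9 | step 9 | 5-hydroxy-8-(3-methylbut-2-en-1-yl)-2-(methylsulfanyl)-7-[(triisopropylsilyl)oxy]-4H-chromen-4-one | Oc1cc(O[Si](C(C)C)(C(C)C)C(C)C)c(CC=C(C)C)c2oc(SC)cc(=O)c12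
F10 | step 9 | rac-5-hydroxy-2-(methanesulfinyl)-8-(3-methylbut-2-en-1-yl)-7-[(triisopropylsilyl)oxy]-4H-chromen-4-one | Oc1cc(O[Si](C(C)C)(C(C)C)C(C)C)c(CC=C(C)C)c2oc(S(C)=O)cc(=O)c12
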